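## Retrosynthetic overview

- The target is the (3S)-isoflavanone. It is disconnected at the C3–aryl bond into a racemic 3-bromochroman-4-one, used as an enolonium (a2) equivalent, and the arylzinc iodide of the chromene B/D fragment.
- A stereoconvergent Ni/chiral-pybox coupling forms this bond and sets C3 in the last step.
- The bromoketone comes from CuBr2 α-bromination of 5-hydroxy-7-methoxychroman-4-one, made by selective 7-O-methylation of 5,7-dihydroxychroman-4-one, itself from phloroglucinol and 3-chloropropanoic acid.
- The arylzinc comes from 6-bromo-7-methoxy-2,2-dimethyl-2H-chromene, made from 4-bromo-3-methoxyphenol and prenal.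
- Ring order: the pyranone ring C is closed on the phloroglucinol ring A first; the 2H-pyran ring D is closed separately on the B-ring phenol; the two halves are joined last and no ring is formed after the stereocentre.

Assumption: the sense of induction of the pybox ligand on this new substrate class cannot be predicted with certainty, so the ligand antipode that gives (3S) is fixed in a pilot run (chiral HPLC/ECD); both antipodes are available.

## Route

Step 1
Reactants: 1 phloroglucinol; 2 3-chloropropanoic acid
Product: 4 5,7-dihydroxychroman-4-one, via aryl 2-chloroethyl ketone 3 (not isolated)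
Conditions: TfOH (3 equiv), 80 °C, 1 h; then poured into 2 M aq NaOH, 0 °C → rt, 2 h; HCl to pH 2
Reagents that add atoms: none
Why: Friedel–Crafts (Fries-type) acylation of the C3-symmetric triol in TfOH can give only one ortho-hydroxyaryl ketone, and its phenoxide then closes the pyranone ring by intramolecular Williamson displacement of chloride.

Step 2
Reactants: 4 5,7-dihydroxychroman-4-one
Product: 5 5-hydroxy-7-methoxychroman-4-one
Conditions: Me2SO4 (1.05 equiv), K2CO3 (1.1 equiv), acetone, reflux, 3 h
Reagents that add atoms: dimethyl sulfate, COS(=O)(=O)OC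
Why: Williamson O-methylation is selective for the 7-OH because the 5-OH is locked in a hydrogen bond to the C4 carbonyl and is much less nucleophilic.

Step 3
Reactants: 5 5-hydroxy-7-methoxychroman-4-one
Product: 6 rac-3-bromo-5-hydroxy-7-methoxychroman-4-one
Conditions: CuBr2 (2.1 equiv), EtOAc/CHCl3 1:1, reflux, 4 h
Reagents that add atoms: copper(II) bromide, [Cu+2].[Br-].[Br-]
Why: CuBr2 α-bromination of a ketone goes through the copper-bound enol and is the standard way to brominate hydroxyaryl ketones at the α-carbon and not on the ring; the new C3 centre is racemic on purpose, since step 5 is stereoconvergent.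

Step 4
Reactants: 7 4-bromo-3-methoxyphenol; 8 3-methylbut-2-enal (prenal)
Product: 9 6-bromo-7-methoxy-2,2-dimethyl-2H-chromene
Conditions: PhB(OH)2 (1.0 equiv, recovered), AcOH, toluene, reflux, Dean–Stark, 24 h
Reagents that add atoms: none
Why: Boronic acid-templated ortho-condensation of the phenol with the enal gives an o-quinone methide that closes by oxa-6π electrocyclisation, and the ortho carbon para to OMe reacts in preference to the hindered one between OH and OMe.

Step 5
Reactants: 6 rac-3-bromo-5-hydroxy-7-methoxychroman-4-one; 9 6-bromo-7-methoxy-2,2-dimethyl-2H-chromene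
Product: 14 (3S)-5-hydroxy-7-methoxy-3-(7-methoxy-2,2-dimethyl-2H-chromen-6-yl)chroman-4-one, via 5-O-TMS bromoketone 10 (not isolated), via arylmagnesium bromide 11 (not isolated), via arylzinc iodide 12 (not isolated), via 5-O-TMS isoflavanone 13 (not isolated)
Conditions: (i) 6, BSA (1.5 equiv), CH2Cl2, 40 °C, then high vacuum; (ii) 9 (1.6 equiv), Mg, THF, 40 °C; ZnI2 (1.6 equiv), rt; (iii) NiCl2·glyme (10 mol%), chiral Ph-pybox-type ligand (13 mol%), glyme/THF, −30 °C, 12 h; (iv) 5% aq citric acid, 0 °C
Reagents that add atoms: none
Why: Proposed new method: the racemic α-bromoketone acts as an enolonium (a2) equivalent in a Ni/pybox stereoconvergent Negishi arylation (closest known reaction type: Ni/pybox asymmetric cross-coupling of racemic acyclic α-bromoketones with arylzinc iodides at −30 °C), here extended to a cyclic 3-bromochroman-4-one — Ni abstracts bromine to give a planar α-keto radical common to both enantiomers of 10, the chiral aryl–nickel complex captures it and reductively eliminates with ligand-controlled facial selectivity to set C3 as S, the cold non-basic medium leaves the acidic C3–H untouched, and the labile aryl TMS ether (which keeps the phenol from quenching 12 or chelating Ni) is lost in the citric acid work-up.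

## Compound list

1 | phloroglucinol (benzene-1,3,5-triol) | Oc1cc(O)cc(O)c1 | starting material
2 | 3-chloropropanoic acid | OC(=O)CCCl | starting material
3 | 3-chloro-1-(2,4,6-trihydroxyphenyl)propan-1-one | O=C(CCCl)c1c(O)cc(O)cc1O | intermediate (not isolated)
4 | 5,7-dihydroxychroman-4-one | O=C1CCOc2cc(O)cc(O)c12 | intermediate
5 | 5-hydroxy-7-methoxychroman-4-one | COc1cc(O)c2C(=O)CCOc2c1 | intermediate
6 | rac-3-bromo-5-hydroxy-7-methoxychroman-4-one | COc1cc(O)c2C(=O)C(Br)COc2c1 | intermediate
7 | 4-bromo-3-methoxyphenol | COc1cc(O)ccc1Br | starting material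
8 | 3-methylbut-2-enal (prenal) | CC(C)=CC=O | starting material
9 | 6-bromo-7-methoxy-2,2-dimethyl-2H-chromene | COc1cc2OC(C)(C)C=Cc2cc1Br | intermediate
10 | rac-3-bromo-7-methoxy-5-(trimethylsilyloxy)chroman-4-one | COc1cc(O[Si](C)(C)C)c2C(=O)C(Br)COc2c1 | intermediate (not isolated)
11 | (7-methoxy-2,2-dimethyl-2H-chromen-6-yl)magnesium bromide | COc1cc2OC(C)(C)C=Cc2cc1[Mg]Br | intermediate (not isolated)
12 | (7-methoxy-2,2-dimethyl-2H-chromen-6-yl)zinc iodide | COc1cc2OC(C)(C)C=Cc2cc1[Zn]I | intermediate (not isolated)
13 | (3S)-7-methoxy-3-(7-methoxy-2,2-dimethyl-2H-chromen-6-yl)-5-(trimethylsilyloxy)chroman-4-one | COc1cc(O[Si](C)(C)C)c2c(c1)OC[C@H](c1cc3c(cc1OC)OC(C)(C)C=C3)C2=O | intermediate (not isolated)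
14 | (3S)-5-hydroxy-7-methoxy-3-(7-methoxy-2,2-dimethyl-2H-chromen-6-yl)chroman-4-one | COc1cc(O)c2c(c1)OC[C@H](c1cc3c(cc1OC)OC(C)(C)C=C3)C2=O | target

## Step count and risks

Total steps: 5. Longest linear sequence: 4 (steps 1, 2, 3, 5); step 4 is the convergent branch.

The three steps most likely to fail:

**Step 5 (key coupling).** The risks are low ee or low conversion on a cyclic, β-oxygenated bromoketone, β-hydride loss to the chromone, and a sluggish ortho-methoxy arylzinc. The fallback sets out from 10 and 12 and comes back to the route at 13. It makes the C–C bond and the stereocentre in separate operations. 10 and 12 are coupled with an achiral, less crowded catalyst (NiCl2·glyme, 4,4′-di-tert-butyl-2,2′-bipyridine, THF, 0 °C) to give racemic 7-methoxy-3-(7-methoxy-2,2-dimethyl-2H-chromen-6-yl)-5-(trimethylsilyloxy)chroman-4-one F1. The citric acid work-up gives racemic 5-hydroxy-7-methoxy-3-(7-methoxy-2,2-dimethyl-2H-chromen-6-yl)chroman-4-one F2; material of poor ee from step 5 can be used in its place. TMSOTf/Et3N (CH2Cl2, 0 °C) converts it into the bis-silyl enol ether 7-methoxy-3-(7-methoxy-2,2-dimethyl-2H-chromen-6-yl)-4,5-bis(trimethylsilyloxy)-2H-chromene F3. Catalytic enantioselective protonation of F3 at C3 (5 mol% BINOL-derived N-triflyl thiophosphoramide, PhOH 1.1 equiv, toluene, −20 °C → rt; catalyst antipode chosen for 3S) gives 13, and the same work-up gives 14.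

**Step 3 (α-bromination).** The risks are ring bromination of the very electron-rich A ring, dibromination, or HBr loss to the chromone. The fallback sets out from 5 and comes back at 6. It brominates a preformed enol silane with the phenol masked: TMSOTf (2.3 equiv)/Et3N (CH2Cl2, 0 °C) gives 7-methoxy-4,5-bis(trimethylsilyloxy)-2H-chromene F4. NBS (1.0 equiv, THF, −78 °C) attacks only the enol ether carbon C3 to give 10, and aqueous work-up gives 6.

**Step 4 (chromene formation).** The risks are a low yield with a mono-phenol and some of the regioisomer from closure at the hindered ortho carbon. The fallback sets out from 7 and comes back at 9. 7 is O-alkylated with 3-chloro-3-methylbut-1-yne (K2CO3, KI, cat. CuI, acetone, 60 °C) to give 1-bromo-2-methoxy-4-[(2-methylbut-3-yn-2-yl)oxy]benzene F5. Heating F5 in N,N-diethylaniline at 190 °C (aromatic propargyl Claisen rearrangement, [1,5]-H shift, oxa-6π electrocyclisation) gives 9, which is separated from the minor regioisomer by chromatography.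

## Further compounds

F1 | step 5 | racemic 7-methoxy-3-(7-methoxy-2,2-dimethyl-2H-chromen-6-yl)-5-(trimethylsilyloxy)chroman-4-one | COc1cc(O[Si](C)(C)C)c2c(c1)OCC(c1cc3c(cc1OC)OC(C)(C)C=C3)C2=O
F2 | step 5 | racemic 5-hydroxy-7-methoxy-3-(7-methoxy-2,2-dimethyl-2H-chromen-6-yl)chroman-4-one | COc1cc(O)c2c(c1)OCC(c1cc3c(cc1OC)OC(C)(C)C=C3)C2=O
F3 | step 5 | 7-methoxy-3-(7-methoxy-2,2-dimethyl-2H-chromen-6-yl)-4,5-bis(trimethylsilyloxy)-2H-chromene | COc1cc(O[Si](C)(C)C)c2c(c1)OCC(c1cc3c(cc1OC)OC(C)(C)C=C3)=C2O[Si](C)(C)C
F4 | step 3 | 7-methoxy-4,5-bis(trimethylsilyloxy)-2H-chromene | COc1cc(O[Si](C)(C)C)c2C(O[Si](C)(C)C)=CCOc2c1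
F5 | step 4 | 1-bromo-2-methoxy-4-[(2-methylbut-3-yn-2-yl)oxy]benzene | COc1cc(OC(C)(C)C#C)ccc1Br
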